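**Retrosynthetic overview**
1. The target is two 5,7-dimethoxycoumarin-8-yl units on a 1,4-dimethylcyclohex-3-ene (carbocycle numbering used below: C1 quaternary carbon, C2 aryl-bearing methine, C3=C4 alkene with methyl on C4, C5 and C6 methylenes). The Z-alkene arm on C1 is cut last, back to an aryl alkyne (semi-hydrogenation), then to a C1-ethynyl compound plus 8-iodo-5,7-dimethoxycoumarin (Sonogashira), the ethynyl group coming from a C1-formyl group.
2. The formyl cyclohexene is cut in one operation at C4–C5 and C1–C2 into two three-carbon pieces. One is a propargylic carbonate ArCH(OCO2Me)–C≡C–CH3 (C2, C3, C4 and its methyl; from the coumarin-8-carbaldehyde and a propynyl Grignard reagent). The other is a B-alkyl-9-BBN carrying a silyl enol ether, R2B–CH2CH2–C(CH3)=CH–OSi (C5, C6, C1 and the formyl carbon; from tiglaldehyde).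
3. Feature that allows this: C2 is at once benzylic to an electron-rich coumarin ring and allylic to the ring C3=C4 bond. C4–C3–C2 is therefore a 1-aryl-3,3-dialkylallyl unit that palladium can hold as a π-allyl and that an aryl allene delivers. Its neighbour C1 is a quaternary carbon whose Z-vinylarene can be carried as a formyl group, which makes C1 an enamine carbon.
4. Order of rings: both coumarin bicycles are bought intact (citropten). The carbocycle is the only ring built; it is closed in step 4 together with both stereocentres. The Z-alkene is made in the last step.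

Key step: step 4

Assumption: the sense of induction of the chiral phosphoric acid in step 4 is assigned by analogy with intermolecular hydridopalladium–enamine allylations; if it proves opposite, the enantiomeric acid is used and nothing else changes.
Abbreviations: 9-BBN = 9-borabicyclo[3.3.1]nonane; (S)-TRIP = (S)-3,3′-bis(2,4,6-triisopropylphenyl)-1,1′-binaphthyl-2,2′-diyl hydrogen phosphate.

**Route**

Step 1
Reactants: 1 5,7-dimethoxy-2H-chromen-2-one (citropten)
Product: 2 5,7-dimethoxy-2-oxo-2H-chromene-8-carbaldehyde
Conditions: Cl2CHOMe, TiCl4, CH2Cl2, 0 °C to rt; then H2O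
Reagents that add atoms: dichloromethyl methyl ether, COC(Cl)Cl; water, O
Why: Rieche formylation, an electrophilic aromatic substitution, should enter at C8 because this position is para to the 5-methoxy and ortho to the 7-methoxy group and is less hindered than C6 between the two methoxy groups; no stereocentre is formed.

Step 2
Reactants: 2 5,7-dimethoxy-2-oxo-2H-chromene-8-carbaldehyde; 3 prop-1-yn-1-ylmagnesium bromide
Product: 5 methyl 1-(5,7-dimethoxy-2-oxo-2H-chromen-8-yl)but-2-yn-1-yl carbonate (racemic), via bromomagnesium alkoxide 4 (not isolated)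
Conditions: THF, −78 °C to −20 °C; then ClCO2Me, −20 °C to 0 °C
Reagents that add atoms: methyl chloroformate, COC(=O)Cl
Why: Nucleophilic addition of the alkynyl Grignard reagent to the aldehyde, which is far more electrophilic than the coumarin lactone at low temperature, followed by O-acylation of the alkoxide in the same flask; the carbinol centre is formed racemic on purpose because step 4 erases it.

Step 3
Reactants: 6 (2E)-2-methylbut-2-enal (tiglaldehyde)
Product: 7 tert-butyl(dimethyl){[(1E)-2-methylbuta-1,3-dien-1-yl]oxy}silane
Conditions: TBSOTf, Et3N, Et2O, 0 °C to rt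
Reagents that add atoms: tert-butyldimethylsilyl trifluoromethanesulfonate, CC(C)(C)[Si](C)(C)OS(=O)(=O)C(F)(F)F
Why: Soft enolisation of the enal (γ-deprotonation of the O-silylated oxocarbenium ion by the amine) is the standard silyl triflate route to 1-silyloxy-1,3-dienes and should give mainly the 1E isomer; no stereocentre is formed and the enol ether geometry is of no consequence later.

Step 4
Reactants: 5 methyl 1-(5,7-dimethoxy-2-oxo-2H-chromen-8-yl)but-2-yn-1-yl carbonate (racemic); 7 tert-butyl(dimethyl){[(1E)-2-methylbuta-1,3-dien-1-yl]oxy}silane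
Product: 11 (1S,2S)-2-(5,7-dimethoxy-2-oxo-2H-chromen-8-yl)-1,4-dimethylcyclohex-3-ene-1-carbaldehyde (aryl and formyl cis), via alkylborane 8 (not isolated), via allenyl silyl enol ether 9 (not isolated), via allenyl aldehyde 10 (not isolated)
Conditions: 9-BBN, THF, 0 °C to rt; then 5, Pd(PPh3)4 (5 mol %), 60 °C; then Ph2CHNH2 (40 mol %), (S)-TRIP (10 mol %), H2O (2 equiv), toluene, 60 °C
Reagents that add atoms: water, O
Why: Proposed new method: in the first stage zerovalent palladium ionises propargylic carbonate 5 to a σ-allenylpalladium methoxide, the methoxide activates B-alkyl-9-BBN 8 for transmetalation, and reductive elimination joins the primary sp3 carbon to the methyl-bearing alkyne carbon to give allene 9 (ring bond C4–C5); in the second stage the phosphoric acid turns the same palladium into a hydride that adds to the central allene carbon to give a 1-aryl-3,3-dialkyl-π-allylpalladium, while benzhydrylamine and water convert the silyl enol ether into the enamine of α-branched aldehyde 10, whose α-carbon attacks the aryl-bearing allyl terminus (ring bond C1–C2). The closest known reaction types are the base-free palladium-catalysed coupling of propargylic carbonates with organoboranes to give allenes and the hydridopalladium–enamine α-allylation of α-branched aldehydes with allenes or alkynes under chiral phosphoric acid and primary amine catalysis, both intermolecular; new here are their union in one flask and the ring-closing attack at the internal, aryl-substituted allyl terminus. The cyclohexene closes in a 6-endo mode with respect to the allyl unit (all three allyl carbons become ring members, the only alternative being attack at the tertiary terminus to a strained cyclobutane); closure needs the tether anti on the allyl unit, and this isomer is reached because allene, 1,3-dienes and the syn and anti allyl complexes interconvert through reversible β-hydride elimination, which should also make the step stereoconvergent from racemic 5. The quaternary stereocentre C1 is set by the chiral phosphate, which is hydrogen-bonded to the enamine N–H and ion-paired with the allylpalladium cation and so exposes one enamine face. The benzylic stereocentre C2 is set relative to C1 by the compact boat-like cyclic transition state, in which the CH=N unit of the enamine lies over the central allyl CH and the methyl group takes the position next to the syn aryl group, so that aryl and formyl end up cis. The step needs the hydride to choose the allene over the two coumarin C3=C4 bonds and the enamine to attack through carbon, which the high reactivity of allenes toward hydropalladation, the reversibility of any addition to the lactone alkenes and the bulk of the N-benzhydryl group should secure.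

Step 5
Reactants: 11 (1S,2S)-2-(5,7-dimethoxy-2-oxo-2H-chromen-8-yl)-1,4-dimethylcyclohex-3-ene-1-carbaldehyde
Product: 12 8-[(1R,6S)-6-ethynyl-3,6-dimethylcyclohex-2-en-1-yl]-5,7-dimethoxy-2H-chromen-2-one
Conditions: dimethyl (1-diazo-2-oxopropyl)phosphonate, K2CO3, MeOH, 0 °C to rt
Reagents that add atoms: dimethyl (1-diazo-2-oxopropyl)phosphonate, COP(=O)(OC)C(=[N+]=[N-])C(C)=O
Why: Seyferth–Gilbert homologation in the Ohira–Bestmann variant should turn the non-enolisable, α-quaternary aldehyde into the terminal alkyne under mild carbonate conditions that leave the lactones (re-closed on acidic work-up if opened) and both stereocentres untouched.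

Step 6
Reactants: 1 5,7-dimethoxy-2H-chromen-2-one (citropten)
Product: 13 8-iodo-5,7-dimethoxy-2H-chromen-2-one
Conditions: N-iodosuccinimide, CF3CO2H (cat.), MeCN, 0 °C to rt
Reagents that add atoms: N-iodosuccinimide, O=C1CCC(=O)N1I
Why: Electrophilic aromatic iodination with an acid-activated N-iodoimide should go to C8 for the same electronic and steric reasons as the formylation in step 1; no stereocentre is formed.

Step 7
Reactants: 12 8-[(1R,6S)-6-ethynyl-3,6-dimethylcyclohex-2-en-1-yl]-5,7-dimethoxy-2H-chromen-2-one; 13 8-iodo-5,7-dimethoxy-2H-chromen-2-one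
Product: 14 8-{[(1S,2R)-2-(5,7-dimethoxy-2-oxo-2H-chromen-8-yl)-1,4-dimethylcyclohex-3-en-1-yl]ethynyl}-5,7-dimethoxy-2H-chromen-2-one
Conditions: PdCl2(PPh3)2 (5 mol %), CuI (10 mol %), Et3N, DMF, 60 °C
Reagents that add atoms: none
Why: Sonogashira coupling (oxidative addition of the aryl iodide, copper acetylide transmetalation, reductive elimination) should join the second coumarin to the neopentyl-type terminal alkyne without touching the stereocentres.

Step 8
Reactants: 14 8-{[(1S,2R)-2-(5,7-dimethoxy-2-oxo-2H-chromen-8-yl)-1,4-dimethylcyclohex-3-en-1-yl]ethynyl}-5,7-dimethoxy-2H-chromen-2-one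
Product: 15 8-[(Z)-2-[(1R,2R)-2-(5,7-dimethoxy-2-oxo-2H-chromen-8-yl)-1,4-dimethylcyclohex-3-en-1-yl]ethenyl]-5,7-dimethoxy-2H-chromen-2-one (CNP0164660.3)
Conditions: H2 (1 atm), Pd on CaCO3 poisoned with Pb(OAc)2, quinoline, EtOAc, rt
Reagents that add atoms: none
Why: Lindlar-type semi-hydrogenation delivers both hydrogens to one face of the alkyne on the poisoned palladium surface and so should give the Z alkene, while the trisubstituted ring alkene and the conjugated lactone C3=C4 bonds are not reduced under these conditions.

**Compound list**
1 | 5,7-dimethoxy-2H-chromen-2-one (citropten) | COc1cc(OC)c2ccc(=O)oc2c1 | starting material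
2 | 5,7-dimethoxy-2-oxo-2H-chromene-8-carbaldehyde | COc1cc(OC)c2ccc(=O)oc2c1C=O | intermediate
3 | prop-1-yn-1-ylmagnesium bromide | CC#C[Mg]Br | starting material
4 | bromomagnesium 1-(5,7-dimethoxy-2-oxo-2H-chromen-8-yl)but-2-yn-1-olate (racemic, not isolated) | CC#CC(O[Mg]Br)c1c(OC)cc(OC)c2ccc(=O)oc12 | intermediate
5 | methyl 1-(5,7-dimethoxy-2-oxo-2H-chromen-8-yl)but-2-yn-1-yl carbonate (racemic) | CC#CC(OC(=O)OC)c1c(OC)cc(OC)c2ccc(=O)oc12 | intermediate
6 | (2E)-2-methylbut-2-enal (tiglaldehyde) | C/C=C(\C)C=O | starting material
7 | tert-butyl(dimethyl){[(1E)-2-methylbuta-1,3-dien-1-yl]oxy}silane | C=C/C(C)=C/O[Si](C)(C)C(C)(C)C | intermediate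
8 | 9-[(3E)-4-{[tert-butyl(dimethyl)silyl]oxy}-3-methylbut-3-en-1-yl]-9-borabicyclo[3.3.1]nonane (not isolated) | CC(C)(C)[Si](C)(C)O/C=C(\C)CCB1C2CCCC1CCC2 | intermediate
9 | 8-[(5E)-6-{[tert-butyl(dimethyl)silyl]oxy}-3,5-dimethylhexa-1,2,5-trien-1-yl]-5,7-dimethoxy-2H-chromen-2-one (racemic allene, not isolated) | COc1cc(OC)c2ccc(=O)oc2c1C=C=C(C)CC/C(C)=C/O[Si](C)(C)C(C)(C)C | intermediate
10 | 6-(5,7-dimethoxy-2-oxo-2H-chromen-8-yl)-2,4-dimethylhexa-4,5-dienal (stereoisomer mixture, not isolated) | COc1cc(OC)c2ccc(=O)oc2c1C=C=C(C)CCC(C)C=O | intermediate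
11 | (1S,2S)-2-(5,7-dimethoxy-2-oxo-2H-chromen-8-yl)-1,4-dimethylcyclohex-3-ene-1-carbaldehyde (aryl and formyl cis) | O=C[C@@]1(C)CCC(C)=C[C@H]1c1c(OC)cc(OC)c2ccc(=O)oc12 | intermediate
12 | 8-[(1R,6S)-6-ethynyl-3,6-dimethylcyclohex-2-en-1-yl]-5,7-dimethoxy-2H-chromen-2-one | C#C[C@@]1(C)CCC(C)=C[C@H]1c1c(OC)cc(OC)c2ccc(=O)oc12 | intermediate
13 | 8-iodo-5,7-dimethoxy-2H-chromen-2-one | COc1cc(OC)c2ccc(=O)oc2c1I | intermediate
14 | 8-{[(1S,2R)-2-(5,7-dimethoxy-2-oxo-2H-chromen-8-yl)-1,4-dimethylcyclohex-3-en-1-yl]ethynyl}-5,7-dimethoxy-2H-chromen-2-one | COc1cc(OC)c2ccc(=O)oc2c1C#C[C@@]1(C)CCC(C)=C[C@H]1c1c(OC)cc(OC)c2ccc(=O)oc12 | intermediate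
15 | 8-[(Z)-2-[(1R,2R)-2-(5,7-dimethoxy-2-oxo-2H-chromen-8-yl)-1,4-dimethylcyclohex-3-en-1-yl]ethenyl]-5,7-dimethoxy-2H-chromen-2-one | COc1cc(OC)c2ccc(=O)oc2c1/C=C\[C@@]1(C)CCC(C)=C[C@H]1c1c(OC)cc(OC)c2ccc(=O)oc12 | target

**Step count**
Total steps: 8. Longest linear sequence: 6 steps (steps 1, 2, 4, 5, 7, 8, from citropten).

**Steps most likely to fail**

1. Step 4 (Proposed new method). The hydridopalladium stage may stall at the allene or diene stage because the borinate by-product sequesters the acid and amine. Amination of the allyl intermediate may compete with C-attack. The ring closure may proceed with too little facial discrimination. The silyl enol ether may be lost during the borane coupling. The fallback uses known chemistry and sets out from aldehyde 2. Wittig olefination of 2 with 1-(triphenylphosphoranylidene)propan-2-one (toluene, 90 °C) should give (3E)-4-(5,7-dimethoxy-2-oxo-2H-chromen-8-yl)but-3-en-2-one F1. Methylenation of the ketone with Ph3P=CH2 (from Ph3PCH3Br and KN(SiMe3)2, THF, −78 °C to 0 °C) should give 5,7-dimethoxy-8-[(1E)-3-methylbuta-1,3-dien-1-yl]-2H-chromen-2-one F2. An enantioselective Diels–Alder reaction of F2 with 2-methylprop-2-enal under a chiral oxazaborolidinium Lewis acid (CH2Cl2, −78 °C), ortho-regioselective and endo for the formyl group, should give the cis aryl/formyl cyclohexene and so come back to the route at 11.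

2. Step 8. Hydrogen delivery to an alkyne shielded by the quaternary carbon and the ortho,ortho′-disubstituted arene may be slow, and forcing it may erode chemoselectivity (over-reduction, reduction of the lactone C3=C4 bonds). The fallback sets out from aldehyde 11 and forms the Z alkene by olefination and coupling instead of reduction. Stork–Zhao olefination of 11 with Ph3P=CHI (from (iodomethyl)triphenylphosphonium iodide and NaN(SiMe3)2, THF/DMPU, −78 °C) should give 8-[(1R,6S)-6-[(Z)-2-iodoethenyl]-3,6-dimethylcyclohex-2-en-1-yl]-5,7-dimethoxy-2H-chromen-2-one F3. Iodide 13 is stannylated with (Bu3Sn)2 and Pd(PPh3)4 (toluene, 100 °C) to 5,7-dimethoxy-8-(tributylstannyl)-2H-chromen-2-one F4. Stille coupling of F3 with F4 (Pd(PPh3)4, CuI, CsF, DMF, 45 °C) should proceed with retention of alkene geometry and come back to the route at the target 15, so that steps 5, 7 and 8 are not needed.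

3. Step 1. The formylating electrophile may attack C6 as well as C8, or formylate twice, giving aldehyde mixtures that are hard to separate. The fallback sets out from iodide 13 (step 6), whose bulkier, softer electrophile should discriminate better between C8 and the doubly flanked C6 and which can be purified by crystallisation. Palladium-catalysed reductive carbonylation of 13 (Pd(OAc)2, 1,3-bis(diphenylphosphino)propane, CO (1 atm), HCO2Na, DMF, 90 °C) should introduce the formyl group and come back to the route at 2; no new compound is made (F0).

**Further compounds**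
F1 | step 4 | (3E)-4-(5,7-dimethoxy-2-oxo-2H-chromen-8-yl)but-3-en-2-one | CC(=O)/C=C/c1c(OC)cc(OC)c2ccc(=O)oc12
F2 | step 4 | 5,7-dimethoxy-8-[(1E)-3-methylbuta-1,3-dien-1-yl]-2H-chromen-2-one | CC(=C)/C=C/c1c(OC)cc(OC)c2ccc(=O)oc12
F3 | step 8 | 8-[(1R,6S)-6-[(Z)-2-iodoethenyl]-3,6-dimethylcyclohex-2-en-1-yl]-5,7-dimethoxy-2H-chromen-2-one | I/C=C\[C@@]1(C)CCC(C)=C[C@H]1c1c(OC)cc(OC)c2ccc(=O)oc12
F4 | step 8 | 5,7-dimethoxy-8-(tributylstannyl)-2H-chromen-2-one | CCCC[Sn](CCCC)(CCCC)c1c(OC)cc(OC)c2ccc(=O)oc12
F0 | step 1 | none | none
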